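## The problem

The target is a germacranolide: a ten-membered carbocycle trans-fused at C6/C7 to an α-methylene-γ-lactone. It carries a methacrylate at C8, a trans-epoxide at C1/C10, a cis-epoxide at C2/C3, an exocyclic methylene at C4 and a secondary alcohol at C5, with eight stereocentres (1R,2S,3S,5R,6S,7R,8S,10R). C6, C7 and C8 (6α-O, 7β-C, 8α-O) are contiguous and are most safely set on a six-membered ring. Once the trans-lactone exists it also fixes the shape of the medium ring and so decides from which side C1=C10, C2=C3 and C5 are reached. The other five centres sit on carbons that are sp2 in a less oxidised ring, so they must come from face-selective additions to a (1(10)E,2Z,4E)-triene or its descendants. C5 needs care: its oxygen is anti to the C6 lactone oxygen (zig-zag C4–C7). Oxygen delivered to the open face of a 4E-alkene ends up syn, because allylic strain holds H-6 in the alkene plane and C7 covers the other face; C5 must therefore receive hydrogen, not oxygen, in its last bond-forming step. The molecule will not survive rough treatment: two Michael acceptors (lactone methylene, methacrylate), a bis-epoxide next to an allylic alcohol, and a lactone flanked by oxygen functions at C5 and C8 rule out strong base, strong acid, nucleophiles and hydrogenation once the ten-membered ring exists. The enabling feature is that C10=C1–C2=C3–C4=C5, read through the two epoxides and the C4(=CH2)–C5 carbinol, is the E,Z,E triene that conrotatory 6π opening of a trans-fused eudesma-1,3-diene across C5–C10 gives. Rings A and B of a decalin can therefore carry the stereochemical work and the medium ring is unveiled late.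

## Retrosynthesis

**32 to 31 (C5–H).** The C5 carbinol is cut back to ketone 31. Hydride entering the outer face of the exocyclic enone leaves the hydroxyl on the inner side, which is the anti relationship to O6 that outer-face oxygen delivery cannot give. The forward step must be a clean 1,2-reduction beside a lactone, an ester and two epoxides.

**31 to 30 (O–C2, O–C3).** The cis-epoxide is removed while C4=C15 is still part of an enone. The methylene is then electron-poor and C2=C3 is the only alkene left for an electrophilic oxidant, so the site question that would arise beside a free 4(15)-en-5-ol does not occur.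

**30 to 28 (C5–O formed, C15–H lost).** The enone is traced to the 4E-alkene with its own C15 methyl by a Schenck ene reaction followed by dehydration of the hydroperoxide. A [2,3] shift of a C15 sulfoxide or selenoxide was weighed against this and dropped for three reasons: an aryl chalcogenide is a second chromophore with a weak allylic bond in the photochemical step; the sulfoxide shift needs temperatures at which the triene recloses; and it would set C5 with the wrong configuration. The ene route also makes the decalin precursor simpler, since C15 needs no functional group.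

**28 to 26 through 27 (C5–C10 σ bond; C1=C10 and C4=C5 π bonds).** The key cut. Triene 27 comes from the trans-fused diene 26 by photochemical conrotatory opening. It is not isolated: its most electron-rich alkene is epoxidised cold, which ends both thermal reclosure and photo-equilibration. The alternative of closing a ten-membered ring from an open chain is avoided altogether.

**26 to 22 (ring A diene; ester).** The 1,3-diene is the reduction product of dienyl triflate 23 from the 1-en-3-one 22. No strong base is needed, and the methacrylate is put on last (24, 25, 26).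

**22 to 19 (C1=C2, C11=C13; C5–H).** Both unsaturations of 22 come from one double selenoxide elimination on the saturated keto lactone 20. Compound 20 is the hydrogenation product of enone lactone 19, the step that sets the trans ring fusion from the α face.

**19 to 12 (C6–O, C12 oxidation).** The lactone is taken apart into 6α-hydroxy enone 16 and an isopropenyl group. C6 oxygen comes stereospecifically from the 5α,6α-epoxide 14 of the deconjugated ketal 13, and C12 from allylic oxidation (17) and oxidative lactonisation. A γ-bromination and displacement route is shorter but gives no control at C6.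

**12 to 7 + 8 (C1–C10, C4–C5).** Robinson annulation of ethyl vinyl ketone 8 onto ketone 7 through a chiral imine builds ring A and the C10 quaternary centre under reagent control.

**7 to 1 (C8–O; carbonyl transposition).** Ketone 7 is a dihydrocarvone with oxygen on the carbon next to the isopropenyl carbon. That carbon is the α′-position of carvone once the carbonyl is moved across the ring by a Wharton transposition (2 to 6). The transposition reverses the ring numbering, so (S)-carvone 1 is the correct antipode.

## Roads not taken

**Alternative 1:** The ring is cut at C5–C6. InCl3 transmetalates an α-alkoxyallyl stannane to the γ-alkoxyallylindium species, which adds through C5 to a C6 aldehyde; the C6 alkoxide then lactonises to give A1 (ten-membered trans-fused lactone with C5 MOM ether, C4 methylene and the 1(10)E,2Z-diene).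
- Merits: one step makes the ring, the C5–C6 bond, both carbinol centres and the C4 methylene. The closed transition state of γ-alkoxyallyl additions gives the anti 1,2-dioxygen pattern that the target has at C5/C6. Here it is better than the chosen plan, which reaches C5 only through an ene reaction and a reduction.
- Weak points: a ten-membered ring is closed at high dilution onto an α-branched aldehyde that can epimerise at C7. The stannane, the Z-alkene and the E-trisubstituted alkene must all be carried in an open chain. A1 still needs lactone methylenation, MOM removal beside acid-labile allylic systems, silyl-to-methacrylate exchange, and two epoxidations that must spare a C4 methylene already present.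
- Comparison: the chosen plan offers a ring that is unveiled from a rigid decalin and a short endgame in which the methylene is an enone when the last epoxide is made.

**Alternative 2:** The cut runs through the diene. Ring-closing enyne metathesis of a C3≡C4 alkyne with a C2 vinyl epoxide (second-generation Grubbs catalyst, ethylene) forms C2=C3 and C4=C15 and gives A2.
- Merits: the 1,10-epoxide and the C5 and C8 oxygens are in place before the ring exists, only one epoxidation remains and no photochemistry is needed. It is the most convergent of the four, and its C1/C10 and C5 centres do not depend on medium-ring face selectivity, which the chosen plan cannot claim.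
- Weak points: endo-mode closure to a ten-membered ring must deliver a Z-alkene without geometric control and competes with oligomerisation. The ruthenium carbene is formed next to an epoxide. Two silyl ethers must later be told apart, the lactone methylenated, and C2=C3 epoxidised beside the C4 methylene.
- Comparison: the chosen plan is stronger at the ring-forming event itself, where ring fusion and orbital symmetry fix the Z geometry.

**Alternative 3:** A carvone-derived 6-alkenyl-1-isopropenylcyclohexenol is opened by anionic oxy-Cope rearrangement (KH, 18-crown-6), which cleaves C1–C6, forms C8–C9 and gives the ten-membered dienone A3.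
- Merits: cheap chirality, a thermal and scalable ring expansion with no photostationary limit, and alkene geometry defined by the [3,3] transition state. As a ring-forming step it is at least as reliable as the photochemical opening.
- Weak points: A3 is far from the target. The tertiary C4 silyl ether must be eliminated regioselectively to the methylene, the C6 ketone reduced, the side chain oxidised, lactonised and methylenated, PMB exchanged for methacrylate and both epoxides added, with C7 epimerisable next to the ketone throughout.
- Comparison: the chosen plan has the shorter path after the key step and C6–C8 fixed on a decalin, but pays with a longer approach to the key step and a photoequilibrium.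

Key step: step 20

## Route

Remark: α and β refer to the usual eudesmane drawing (C10 methyl β); for the ten-membered compounds the SMILES strings and CIP descriptors are decisive.

Remark: the silyl ether in 3–24 is tert-butyldiphenylsilyl (TBDPS).

Step 1
Reactants: 1 (S)-(+)-carvone
Product: 2 (5R,6R)-6-hydroxycarvone (hydroxyl trans to the isopropenyl group)
Conditions: KHMDS, THF, −78 °C; 2-(phenylsulfonyl)-3-phenyloxaziridine, −78 °C
Reagents that add atoms: 2-(phenylsulfonyl)-3-phenyloxaziridine, O=S(=O)(c1ccccc1)N1OC1c1ccccc1
Why: Kinetic deprotonation at C6 gives the cross-conjugated enolate, which is hydroxylated (enolate α-hydroxylation by an N-sulfonyloxaziridine) on the face away from the neighbouring isopropenyl group; the trans carbinol is the future C8 and the isopropenyl carbon the future C7.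

Step 2
Reactants: 2 (5R,6R)-6-hydroxycarvone
Product: 3 6-(TBDPS-oxy)carvone
Conditions: TBDPSCl, imidazole, DMF, rt
Reagents that add atoms: tert-butyl(chloro)diphenylsilane, CC(C)(C)[Si](Cl)(c1ccccc1)c1ccccc1
Why: Silylation of the secondary α-hydroxy ketone; this ether is chosen because it must survive acid ketalisation, hydrogenation, lithium amide and peroxides up to step 18.

Step 3
Reactants: 3 6-(TBDPS-oxy)carvone
Product: 4 2,3-epoxy ketone of 3
Conditions: 30% H2O2, NaOH (cat.), MeOH, 0 °C
Reagents that add atoms: hydrogen peroxide, OO
Why: Weitz–Scheffer nucleophilic epoxidation of the enone; the isopropenyl group is inert to alkaline peroxide, and the epoxide configuration (expected anti to the isopropenyl group) is erased again in steps 4 and 5.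

Step 4
Reactants: 4 2,3-epoxy ketone
Product: 5 4-(TBDPS-oxy)-2-methyl-5-isopropenylcyclohex-2-en-1-ol (transposed allylic alcohol)
Conditions: N2H4·H2O, AcOH (cat.), MeOH, 0 °C to rt
Reagents that add atoms: none
Why: Wharton reaction: the epoxy hydrazone fragments with loss of N2 to the allylic alcohol, which moves the oxygen across the ring and puts the silyloxy carbon at the γ-position of the future enone.

Step 5
Reactants: 5 transposed allylic alcohol
Product: 6 4-(TBDPS-oxy)-2-methyl-5-isopropenylcyclohex-2-en-1-one
Conditions: MnO2, CH2Cl2, rt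
Reagents that add atoms: none
Why: MnO2 oxidation of a secondary allylic alcohol, which leaves the silyl ether and the isopropenyl group alone; the product is a γ-silyloxy carvone of the opposite ring numbering, which is why (S)-carvone was needed.

Step 6
Reactants: 6 γ-silyloxy enone
Product: 7 4-(TBDPS-oxy)-2-methyl-5-isopropenylcyclohexan-1-one (all substituents equatorial)
Conditions: L-Selectride, THF, −78 °C; aq. NH4Cl
Reagents that add atoms: none
Why: Conjugate hydride addition of the hindered borohydride to the α-methyl enone (as with carvone itself) and protonation of the enolate; the methyl epimers converge in step 7 in any case.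

Step 7
Reactants: 7 silyloxy dihydrocarvone, 8 ethyl vinyl ketone
Product: 11 2-methyl-2-(3-oxopentyl) diketone (methyl cis to isopropenyl), via ketimine 9 (not isolated), via alkylated ketimine 10 (not isolated)
Conditions: (R)-1-phenylethylamine, TsOH (cat.), toluene, reflux (−H2O); 8, THF, 40 °C; 10% aq. AcOH, rt
Reagents that add atoms: none
Why: Chiral-imine Michael addition: the ketimine reacts through its more substituted secondary enamine tautomer with the enone in an aza-ene-like transition state while the phenylethyl group shields one face. The (R)-amine is the antipode that places the oxopentyl chain trans to the isopropenyl group (future 10β-methyl), and hydrolysis returns the auxiliary.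

Step 8
Reactants: 11 diketone
Product: 12 8α-(TBDPS-oxy)eudesma-4,11-dien-3-one
Conditions: NaOMe (0.2 equiv), MeOH, 60 °C
Reagents that add atoms: none
Why: Intramolecular aldol condensation completes the Robinson annulation; only attack on the ring ketone gives a six-membered enone, and the quaternary C10 cannot epimerise.

Step 9
Reactants: 12 enone
Product: 13 3,3-ethylenedioxy-8α-(TBDPS-oxy)eudesma-5,11-diene
Conditions: ethylene glycol, TsOH (cat.), benzene, reflux (Dean–Stark)
Reagents that add atoms: ethylene glycol, OCCO
Why: Acid-catalysed ketalisation of a 4-en-3-one runs through the dienol ether and leaves the alkene at C5=C6; this deconjugation exposes C6 to electrophilic oxidants.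

Step 10
Reactants: 13 Δ5-ketal
Product: 14 5α,6α-epoxide of 13
Conditions: mCPBA (1.05 equiv), NaHCO3, CH2Cl2, −20 to 0 °C
Reagents that add atoms: mCPBA, OOC(=O)c1cccc(Cl)c1
Why: Prilezhaev epoxidation: the trisubstituted ring alkene is more nucleophilic than the isopropenyl group, and the angular methyl and the 7β side chain leave the α face open; the α-epoxide fixes the C6 oxygen as α.

Step 11
Reactants: 14 epoxy ketal
Product: 16 6α-hydroxy-8α-(TBDPS-oxy)eudesma-4,11-dien-3-one, via epoxy ketone 15 (not isolated)
Conditions: PPTS, acetone–H2O, 40 °C; then Et3N, CH2Cl2, rt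
Reagents that add atoms: water, O
Why: Ketal hydrolysis frees the ketone, and the β,γ-epoxy ketone opens by base-induced β-elimination (E1cB) from C4. The C6–O bond is not touched, so the 6α configuration is retained, and no internal nucleophile is present that could open the epoxide from the β face.

Step 12
Reactants: 16 6α-hydroxy enone
Product: 17 6α,12-dihydroxy-8α-(TBDPS-oxy)eudesma-4,11(13)-dien-3-one
Conditions: SeO2 (0.3 equiv), t-BuOOH, CH2Cl2, rt
Reagents that add atoms: tert-butyl hydroperoxide, CC(C)(C)OO (oxygen relayed by selenium dioxide, O=[Se]=O)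
Why: SeO2-catalysed allylic hydroxylation (ene reaction, then [2,3] shift) of the isopropenyl group at its methyl, CH3 being preferred over the tertiary C7–H; the enone alkene is too electron-poor to react.

Step 13
Reactants: 17 allylic diol
Product: 19 8α-(TBDPS-oxy)-3-oxoeudesma-4,11(13)-dien-6α,12-olide, via lactol 18 (not isolated)
Conditions: TEMPO (0.2 equiv), PhI(OAc)2 (2.5 equiv), CH2Cl2, rt
Reagents that add atoms: none
Why: Oxoammonium oxidation is selective for the primary allylic alcohol; the enal is trapped by the 6α-hydroxyl as the lactol, which is oxidised on to the trans-fused α-methylene lactone (oxidative lactonisation of a 1,4-diol).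

Step 14
Reactants: 19 enone lactone
Product: 20 8α-(TBDPS-oxy)-3-oxo-5αH-eudesman-6α,12-olide (C4 and C11 epimer mixture)
Conditions: H2 (1 atm), Pd/C, EtOAc, rt
Reagents that add atoms: none
Why: Heterogeneous hydrogenation saturates the lactone methylene and, more slowly, the tetrasubstituted enone from the α face (the β face is blocked by the angular methyl, as in santonin-type lactones), which sets the trans ring fusion. C4 and C11 are not controlled and need not be, since both become sp2 again.

Step 15
Reactants: 20 keto lactone
Product: 22 8α-(TBDPS-oxy)-3-oxo-5αH-eudesma-1,11(13)-dien-6α,12-olide, via bis-selenide 21 (not isolated)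
Conditions: LDA (2.3 equiv), THF, −78 °C; PhSeBr (2.3 equiv), −78 °C; then 30% H2O2, pyridine, CH2Cl2, 0 °C to rt
Reagents that add atoms: none
Why: Kinetic deprotonation gives the C2 enolate of the ketone (CH2 before the methyl-bearing CH) and the lactone enolate, and both are selenenylated. Oxidation triggers two selenoxide syn-eliminations, toward C1 and toward the C13 methyl, the ring hydrogen at C7 lying anti to selenium in the trans-fused lactone.

Step 16
Reactants: 22 enone methylene lactone
Product: 23 3-(trifluoromethylsulfonyloxy)-8α-(TBDPS-oxy)eudesma-1,3,11(13)-trien-6α,12-olide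
Conditions: Tf2O, 2,6-di-tert-butyl-4-methylpyridine, CH2Cl2, 0 °C to rt
Reagents that add atoms: trifluoromethanesulfonic anhydride, O=S(=O)(OS(=O)(=O)C(F)(F)F)C(F)(F)F
Why: O-Triflation of the enone and loss of the only enolisable proton (C4–H; C2 is vinylic, C10 quaternary) gives the cross-conjugated dienyl triflate without strong base, so the lactone methylene meets no nucleophile; the C4 epimers converge.

Step 17
Reactants: 23 dienyl triflate
Product: 24 8α-(TBDPS-oxy)eudesma-1,3,11(13)-trien-6α,12-olide
Conditions: Pd(OAc)2 (5 mol %), PPh3, Bu3N, HCO2H, DMF, 50 °C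
Reagents that add atoms: none
Why: Palladium-catalysed formate reduction of a vinyl triflate: oxidative addition to zerovalent palladium, formate exchange, loss of CO2 and C–H reductive elimination give the homoannular 1,3-diene without touching C5 or C10.

Step 18
Reactants: 24 silyl ether
Product: 25 8α-hydroxyeudesma-1,3,11(13)-trien-6α,12-olide
Conditions: TBAF, AcOH, THF, rt
Reagents that add atoms: none
Why: Fluoride cleaves the silyl ether; acetic acid buffers the alkoxide so that neither conjugate addition to the methylene lactone nor migration of the lactone to O8 occurs.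

Step 19
Reactants: 25 alcohol
Product: 26 8α-methacryloyloxy-eudesma-1,3,11(13)-trien-6α,12-olide
Conditions: methacrylic anhydride, Et3N, DMAP (cat.), CH2Cl2, 0 °C to rt
Reagents that add atoms: methacrylic anhydride, C=C(C)C(=O)OC(=O)C(C)=C
Why: DMAP-catalysed acylation of the equatorial 8α-alcohol under mild base; this is the last step that uses a nucleophilic catalyst.

Step 20
Reactants: 26 8α-methacryloyloxy-eudesma-1,3,11(13)-trien-6α,12-olide
Product: 28 (1R,10R)-1,10-epoxygermacra-2Z,4E,11(13)-trien-6α,12-olide 8-methacrylate, via E,Z,E-triene 27 (not isolated)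
Conditions: hν (300 nm lamps, Pyrex), degassed Et2O, −78 °C; then DMDO (acetone solution), −78 to −40 °C
Reagents that add atoms: dimethyldioxirane, CC1(C)OO1
Why: Excitation of the s-cis homoannular diene of 26, the only chromophore absorbing near 300 nm, triggers the allowed conrotatory 6π electrocyclic opening of the doubly allylic C5–C10 σ bond; this is the known photochemistry of trans-fused eudesma-1,3-dienes. No ring is closed by bond formation: the ten-membered ring arises because the bond shared by rings A and B is cut, so no closure mode applies. The opening creates no stereocentre; the trans fusion (5α-H, 10β-methyl) and conrotation turn C6 and C9 outward and give the E,Z,E triene 27 as a helical conformer with the C10 methyl up. Because 27 recloses thermally in the disrotatory sense and is photo-equilibrated with 26, irradiation is stopped at the photostationary state and the cold solution is oxidised at once. DMDO epoxidises C1=C10, the most electron-rich alkene (C4=C5 is deactivated by the allylic lactone oxygen, C2=C3 is only disubstituted, both acrylates are electron-poor), which removes the hexatriene and with it the reclosure path. The new C1 and C10 centres are set by attack on the outer face of the helical triene held by the trans-lactone, which should give the 1R,10R epoxide. The step needs E,Z,E geometry, secured by ring fusion and orbital symmetry, and site selectivity in the epoxidation, secured by the lactone oxygen next to C5.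

Step 21
Reactants: 28 1,10-epoxy diene
Product: 30 (1R,10R)-1,10-epoxy-5-oxogermacra-2Z,4(15),11(13)-trien-6α,12-olide 8-methacrylate, via 5-hydroperoxide 29 (not isolated)
Conditions: O2, tetraphenylporphyrin (cat.), visible light, Ac2O, pyridine, DMAP (cat.), CH2Cl2, 0 °C
Reagents that add atoms: dioxygen, O=O
Why: Schenck ene reaction: singlet oxygen adds to C5 of the trisubstituted 4E-alkene and takes hydrogen from the C15 methyl on the more crowded side of the alkene, while H-6 is held in the alkene plane; [4+2] addition across C2–C5 is impossible because the ring would bridge the diene termini on opposite faces. Acetylation of the hydroperoxide and Kornblum–DeLaMare-type elimination give the enone in the same flask, so the configuration of the hydroperoxide does not matter. C2=C3 has no abstractable allylic hydrogen and the acrylates are electron-poor.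

Step 22
Reactants: 30 exocyclic enone
Product: 31 (1R,2S,3S,10R)-1,10:2,3-diepoxy-5-oxogermacra-4(15),11(13)-dien-6α,12-olide 8-methacrylate
Conditions: DMDO, acetone, 0 °C
Reagents that add atoms: dimethyldioxirane, CC1(C)OO1
Why: Dioxirane epoxidation: C2=C3 is now the only alkene that is not part of an α,β-unsaturated carbonyl unit, so site selectivity is no longer at issue. Attack from the α face, where C2=C3 is flanked by H-1 and not by C10 with its methyl and epoxide oxygen, should give the 2S,3S cis-epoxide.

Step 23
Reactants: 31 diepoxy ketone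
Product: 32 ACon1_002091, (1R,2S,3S,5R,6S,7R,8S,10R)-1,10:2,3-diepoxy-5-hydroxygermacra-4(15),11(13)-dien-6,12-olide 8-methacrylate
Conditions: NaBH4, CeCl3·7H2O, MeOH, −78 °C
Reagents that add atoms: none
Why: Luche reduction gives 1,2-addition to the exocyclic enone at low temperature and spares lactone, ester and epoxides. Hydride should enter from the outer face of the s-trans enone, the face from which oxygen was delivered in step 21, so the hydroxyl is left on the inner side, anti to the C6 lactone oxygen (5R).

## Compound list

1 | (S)-(+)-carvone | CC1=CC[C@@H](CC1=O)C(C)=C | starting material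
2 | (5R,6R)-6-hydroxycarvone (OH trans to isopropenyl) | O[C@H]1C(=O)C(C)=CC[C@@H]1C(C)=C | intermediate
3 | 6-(TBDPS-oxy)carvone | CC(C)(C)[Si](c1ccccc1)(c1ccccc1)O[C@H]1C(=O)C(C)=CC[C@@H]1C(C)=C | intermediate
4 | 2,3-epoxide of 3 (epoxide anti to isopropenyl) | CC(C)(C)[Si](c1ccccc1)(c1ccccc1)O[C@H]1C(=O)[C@@]2(C)O[C@H]2C[C@@H]1C(C)=C | intermediate
5 | 4-(TBDPS-oxy)-2-methyl-5-isopropenylcyclohex-2-en-1-ol (silyloxy trans to isopropenyl) | CC(C)(C)[Si](c1ccccc1)(c1ccccc1)O[C@H]1C=C(C)[C@@H](O)C[C@@H]1C(C)=C | intermediate
6 | 4-(TBDPS-oxy)-2-methyl-5-isopropenylcyclohex-2-en-1-one | CC(C)(C)[Si](c1ccccc1)(c1ccccc1)O[C@H]1C=C(C)C(=O)C[C@@H]1C(C)=C | intermediate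
7 | 4-(TBDPS-oxy)-2-methyl-5-isopropenylcyclohexan-1-one (all-equatorial epimer drawn) | CC(C)(C)[Si](c1ccccc1)(c1ccccc1)O[C@H]1C[C@@H](C)C(=O)C[C@@H]1C(C)=C | intermediate
8 | ethyl vinyl ketone | CCC(=O)C=C | starting material
9 | ketimine of 7 with (R)-1-phenylethylamine | CC(C)(C)[Si](c1ccccc1)(c1ccccc1)O[C@H]1C[C@@H](C)C(=N[C@H](C)c2ccccc2)C[C@@H]1C(C)=C | intermediate
10 | 2-(3-oxopentyl) ketimine (Michael adduct) | CC(C)(C)[Si](c1ccccc1)(c1ccccc1)O[C@H]1C[C@@](C)(CCC(=O)CC)C(=N[C@H](C)c2ccccc2)C[C@@H]1C(C)=C | intermediate
11 | 4-(TBDPS-oxy)-2-methyl-2-(3-oxopentyl)-5-isopropenylcyclohexanone (methyl cis to isopropenyl) | CC(C)(C)[Si](c1ccccc1)(c1ccccc1)O[C@H]1C[C@@](C)(CCC(=O)CC)C(=O)C[C@@H]1C(C)=C | intermediate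
12 | 8α-(TBDPS-oxy)eudesma-4,11-dien-3-one | CC(C)(C)[Si](c1ccccc1)(c1ccccc1)O[C@H]1C[C@@]2(C)CCC(=O)C(C)=C2C[C@@H]1C(C)=C | intermediate
13 | 3,3-ethylenedioxy-8α-(TBDPS-oxy)eudesma-5,11-diene (C4 epimers) | CC(C)(C)[Si](c1ccccc1)(c1ccccc1)O[C@H]1C[C@@]2(C)CCC3(OCCO3)C(C)C2=C[C@@H]1C(C)=C | intermediate
14 | 5α,6α-epoxide of 13 | CC(C)(C)[Si](c1ccccc1)(c1ccccc1)O[C@H]1C[C@@]2(C)CCC3(OCCO3)C(C)[C@@]24O[C@H]4[C@@H]1C(C)=C | intermediate
15 | 5α,6α-epoxy-8α-(TBDPS-oxy)eudesm-11-en-3-one | CC(C)(C)[Si](c1ccccc1)(c1ccccc1)O[C@H]1C[C@@]2(C)CCC(=O)C(C)[C@@]24O[C@H]4[C@@H]1C(C)=C | intermediate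
16 | 6α-hydroxy-8α-(TBDPS-oxy)eudesma-4,11-dien-3-one | CC(C)(C)[Si](c1ccccc1)(c1ccccc1)O[C@H]1C[C@@]2(C)CCC(=O)C(C)=C2[C@@H](O)[C@@H]1C(C)=C | intermediate
17 | 6α,12-dihydroxy-8α-(TBDPS-oxy)eudesma-4,11(13)-dien-3-one | CC(C)(C)[Si](c1ccccc1)(c1ccccc1)O[C@H]1C[C@@]2(C)CCC(=O)C(C)=C2[C@@H](O)[C@@H]1C(CO)=C | intermediate
18 | 6α,12-lactol of the 12-aldehyde (anomers) | CC(C)(C)[Si](c1ccccc1)(c1ccccc1)O[C@H]1C[C@@]2(C)CCC(=O)C(C)=C2[C@H]2OC(O)C(=C)[C@@H]21 | intermediate
19 | 8α-(TBDPS-oxy)-3-oxoeudesma-4,11(13)-dien-6α,12-olide | CC(C)(C)[Si](c1ccccc1)(c1ccccc1)O[C@H]1C[C@@]2(C)CCC(=O)C(C)=C2[C@H]2OC(=O)C(=C)[C@@H]21 | intermediate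
20 | 8α-(TBDPS-oxy)-3-oxo-5αH-eudesman-6α,12-olide (C4 and C11 epimers, left undefined) | CC(C)(C)[Si](c1ccccc1)(c1ccccc1)O[C@H]1C[C@@]2(C)CCC(=O)C(C)[C@@H]2[C@H]2OC(=O)C(C)[C@@H]21 | intermediate
21 | 2,11-bis(phenylseleno) derivative of 20 | CC(C)(C)[Si](c1ccccc1)(c1ccccc1)O[C@H]1C[C@@]2(C)CC([Se]c3ccccc3)C(=O)C(C)[C@@H]2[C@H]2OC(=O)C(C)([Se]c3ccccc3)[C@@H]21 | intermediate
22 | 8α-(TBDPS-oxy)-3-oxo-5αH-eudesma-1,11(13)-dien-6α,12-olide (C4 epimers) | CC(C)(C)[Si](c1ccccc1)(c1ccccc1)O[C@H]1C[C@@]2(C)C=CC(=O)C(C)[C@@H]2[C@H]2OC(=O)C(=C)[C@@H]21 | intermediate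
23 | 3-triflyloxy-8α-(TBDPS-oxy)eudesma-1,3,11(13)-trien-6α,12-olide | CC(C)(C)[Si](c1ccccc1)(c1ccccc1)O[C@H]1C[C@@]2(C)C=CC(OS(=O)(=O)C(F)(F)F)=C(C)[C@@H]2[C@H]2OC(=O)C(=C)[C@@H]21 | intermediate
24 | 8α-(TBDPS-oxy)eudesma-1,3,11(13)-trien-6α,12-olide | CC(C)(C)[Si](c1ccccc1)(c1ccccc1)O[C@H]1C[C@@]2(C)C=CC=C(C)[C@@H]2[C@H]2OC(=O)C(=C)[C@@H]21 | intermediate
25 | 8α-hydroxyeudesma-1,3,11(13)-trien-6α,12-olide | O[C@H]1C[C@@]2(C)C=CC=C(C)[C@@H]2[C@H]2OC(=O)C(=C)[C@@H]21 | intermediate
26 | 8α-methacryloyloxy-eudesma-1,3,11(13)-trien-6α,12-olide (5α-H, 10β-methyl) | C=C(C)C(=O)O[C@H]1C[C@@]2(C)C=CC=C(C)[C@@H]2[C@H]2OC(=O)C(=C)[C@@H]21 | intermediate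
27 | germacra-1(10)E,2Z,4E,11(13)-tetraen-6α,12-olide 8-methacrylate | C=C(C)C(=O)O[C@H]1C/C(C)=C/C=C\C(C)=C\[C@H]2OC(=O)C(=C)[C@@H]21 | intermediate
28 | (1R,10R)-1,10-epoxygermacra-2Z,4E,11(13)-trien-6α,12-olide 8-methacrylate | C=C(C)C(=O)O[C@H]1C[C@@]2(C)O[C@@H]2/C=C\C(C)=C\[C@H]2OC(=O)C(=C)[C@@H]21 | intermediate
29 | 5-hydroperoxy-4(15)-ene from 28 (OOH on the outer face) | C=C(C)C(=O)O[C@H]1C[C@@]2(C)O[C@@H]2/C=C\C(=C)[C@H](OO)[C@H]2OC(=O)C(=C)[C@@H]21 | intermediate
30 | (1R,10R)-1,10-epoxy-5-oxogermacra-2Z,4(15),11(13)-trien-6α,12-olide 8-methacrylate | C=C(C)C(=O)O[C@H]1C[C@@]2(C)O[C@@H]2/C=C\C(=C)C(=O)[C@H]2OC(=O)C(=C)[C@@H]21 | intermediate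
31 | (1R,2S,3S,10R)-1,10:2,3-diepoxy-5-oxogermacra-4(15),11(13)-dien-6α,12-olide 8-methacrylate | C=C(C)C(=O)O[C@H]1C[C@@]2(C)O[C@@H]2[C@H]2O[C@H]2C(=C)C(=O)[C@H]2OC(=O)C(=C)[C@@H]21 | intermediate
32 | ACon1_002091, (1R,2S,3S,5R,6S,7R,8S,10R)-1,10:2,3-diepoxy-5-hydroxygermacra-4(15),11(13)-dien-6,12-olide 8-methacrylate | C=C(C)C(=O)O[C@H]1C[C@@]2(C)O[C@@H]2[C@H]2O[C@H]2C(=C)[C@@H](O)[C@H]2OC(=O)C(=C)[C@@H]21 | target

## Step count and least certain steps

Total step count: 23. Longest linear sequence: 23 steps (1 to 32; ethyl vinyl ketone 8 enters at step 7).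

**Step 20 (key step).** The opening may stall at a photostationary mixture and the triene may reclose or isomerise further before it is trapped. Diene left unconverted is epoxidised as well and lost, and the methacrylate may take part in radical side reactions under irradiation. Fallback: set out from alcohol 25 and move the acylation behind the ring opening. Irradiation of 25 gives the triene alcohol F1, cold DMDO gives the epoxy alcohol F2 (easier to separate from oxidised diene), and methacrylic anhydride with DMAP returns the route to 28.

**Step 21.** The ene reaction may lose site selectivity (hydrogen abstraction at C6, attack on the vinyl epoxide), and the basic acetylation medium may epimerise C6 once the C5 ketone is present. Fallback from 28 by allylic oxidation in place of singlet oxygen: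
- SeO2 with t-BuOOH gives the 15-alcohol F3.
- VO(acac)2 with t-BuOOH epoxidises the allylic alcohol to the 4,5-epoxy alcohol F4.
- PPh3, I2 and imidazole give the epoxy iodide F5.
- Zinc dust in ethanol opens it reductively to the 5-epimeric allylic alcohol F6.
- Dess–Martin oxidation rejoins the route at 30.

**Step 22.** Facial selectivity at C2=C3 rests on a conformational argument and may be poor or reversed. Fallback from 30: NBS in aqueous DME forms the bromohydrin F7 by bromonium formation on the face DMDO prefers and anti attack of water at allylic C3. K2CO3 then closes the epoxide on the opposite face and returns to 31.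

**Step 23.** Hydride may be delivered to the inner face if the enone does not keep the s-trans, alkene-like ring conformation, and some conjugate reduction of the exocyclic enone or lactone methylene may occur. Fallback from 31: if reduction gives the C5 epimer F8, a Mitsunobu reaction with chloroacetic acid (PPh3, DIAD) inverts C5 to the chloroacetate F9, and thiourea with NaHCO3 removes the acyl group to give 32.

**Step 15.** Dianion formation may be incomplete, the ketone enolate may equilibrate toward C4, and the lactone selenoxide may eliminate into the ring to give the butenolide. Fallback from 19, keeping the methylene masked and not rebuilding it: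
- Dimethylamine adds to the lactone methylene to give the amine adduct F10.
- Hydrogenation over Pd/C sets the ring fusion and gives the saturated ketone F11.
- LDA (1 equiv), PhSeBr and NaIO4 give the 1-en-3-one F12.
- MeI followed by NaHCO3 eliminates trimethylamine and returns to 22.

## Further compounds

F1 | step 20 | 8α-hydroxygermacra-1(10)E,2Z,4E,11(13)-tetraen-6α,12-olide | O[C@H]1C/C(C)=C/C=C\C(C)=C\[C@H]2OC(=O)C(=C)[C@@H]21
F2 | step 20 | (1R,10R)-1,10-epoxy-8α-hydroxygermacra-2Z,4E,11(13)-trien-6α,12-olide | O[C@H]1C[C@@]2(C)O[C@@H]2/C=C\C(C)=C\[C@H]2OC(=O)C(=C)[C@@H]21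
F3 | step 21 | 15-hydroxy derivative of 28 | C=C(C)C(=O)O[C@H]1C[C@@]2(C)O[C@@H]2/C=C\C(CO)=C\[C@H]2OC(=O)C(=C)[C@@H]21
F4 | step 21 | 4,5-epoxide of F3 (oxygen on the outer face) | C=C(C)C(=O)O[C@H]1C[C@@]2(C)O[C@@H]2/C=C\[C@@]3(CO)O[C@@H]3[C@H]2OC(=O)C(=C)[C@@H]21
F5 | step 21 | 15-iodide of F4 | C=C(C)C(=O)O[C@H]1C[C@@]2(C)O[C@@H]2/C=C\[C@@]3(CI)O[C@@H]3[C@H]2OC(=O)C(=C)[C@@H]21
F6 | step 21 | (5S)-1,10-epoxy-5-hydroxygermacra-2Z,4(15),11(13)-trien-6α,12-olide 8-methacrylate | C=C(C)C(=O)O[C@H]1C[C@@]2(C)O[C@@H]2/C=C\C(=C)[C@H](O)[C@H]2OC(=O)C(=C)[C@@H]21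
F7 | step 22 | 2-bromo-3-hydroxy bromohydrin of 30 | C=C(C)C(=O)O[C@H]1C[C@@]2(C)O[C@@H]2[C@H](Br)[C@@H](O)C(=C)C(=O)[C@H]2OC(=O)C(=C)[C@@H]21
F8 | step 23 | C5 epimer of 32 (5S) | C=C(C)C(=O)O[C@H]1C[C@@]2(C)O[C@@H]2[C@H]2O[C@H]2C(=C)[C@H](O)[C@H]2OC(=O)C(=C)[C@@H]21
F9 | step 23 | 5-O-chloroacetate of 32 | C=C(C)C(=O)O[C@H]1C[C@@]2(C)O[C@@H]2[C@H]2O[C@H]2C(=C)[C@@H](OC(=O)CCl)[C@H]2OC(=O)C(=C)[C@@H]21
F10 | step 15 | 13-dimethylamino-11,13-dihydro adduct of 19 (C11 epimers) | CC(C)(C)[Si](c1ccccc1)(c1ccccc1)O[C@H]1C[C@@]2(C)CCC(=O)C(C)=C2[C@H]2OC(=O)C(CN(C)C)[C@@H]21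
F11 | step 15 | 4,5-dihydro (5αH) derivative of F10 | CC(C)(C)[Si](c1ccccc1)(c1ccccc1)O[C@H]1C[C@@]2(C)CCC(=O)C(C)[C@@H]2[C@H]2OC(=O)C(CN(C)C)[C@@H]21
F12 | step 15 | 1,2-dehydro derivative of F11 | CC(C)(C)[Si](c1ccccc1)(c1ccccc1)O[C@H]1C[C@@]2(C)C=CC(=O)C(C)[C@@H]2[C@H]2OC(=O)C(CN(C)C)[C@@H]21
A1 | alternative 1 | ten-membered trans-fused γ-lactone with C5 MOM ether, C4 methylene and C8 TBS ether | CC(C)(C)[Si](C)(C)O[C@H]1C/C(C)=C/C=C\C(=C)[C@@H](OCOC)[C@H]2OC(=O)C[C@@H]21
A2 | alternative 2 | ten-membered 1,10-epoxy-(2Z),4(15)-diene lactone with C5 TBS and C8 TES ethers | CC[Si](CC)(CC)O[C@H]1C[C@@]2(C)O[C@@H]2/C=C\C(=C)[C@@H](O[Si](C)(C)C(C)(C)C)[C@H]2OC(=O)C[C@@H]21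
A3 | alternative 3 | ten-membered (1(10)E,2Z)-dien-6-one with C8 PMB ether | COc1ccc(CO[C@H]2C/C(C)=C/C=C\[C@@](C)(O[Si](C)(C)C)[C@@H](O[Si](C)(C)C(C)(C)C)C(=O)[C@@H]2CCO[Si](C)(C)C(C)(C)C)cc1
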